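A charge of substrate, let into any of these set-ups, has reacted only in part when it is read, and the question is in what proportion that reacted part has become target, other capture product or solvolysis product.

in all of them: first nucleophile 0.444 M; second nucleophile 0.740 M
- delta: substrate 0.37 M; a single well-mixed tank run continuously and read at steady state, 2.5 min in it on average
- zeta: substrate 0.37 M (fed, over 2.00 min); a stirred flask in which substrate is dosed at a steady rate over 2.00 min without added volume, worked up at 2.5 min; time 2.5 min
- gamma: substrate 0.37 M; a closed flask charged with all of it at once and left for 2.5 min; time 2.5 min
- beta: substrate 0.37 M; a single well-mixed tank run continuously and read at steady state, 7.50 min in it on average

    intermediate → solvolysis product (k1 = 0.052 /s)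
    substrate → intermediate (k2 = 0.0049 /s)
    first nucleophile + intermediate → target (k3 = 0.94 /M/s)
    second nucleophile → decomposed reagent (k4 = 0.0019 /s)
    second nucleophile + intermediate → other capture product (k5 = 1.6 /M/s)

- the stated concentrations are those of everything mixed, before any reaction; amounts are the same in each set-up
- the feed brings no volume worth counting
- run time (zeta): 2.5 min

* the set-up with the highest share of target in all that became target or other capture product or solvolysis product, at the outlet or at the end ("none" if the first two lie within 2 percentage points) (delta / zeta / gamma / beta / none)
* share of target in all that became target or other capture product or solvolysis product, at the outlet or at the end, delta
* share of target in all that became target or other capture product or solvolysis product, at the outlet or at the end, zeta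
* share of target in all that became target or other capture product or solvolysis product, at the outlet or at the end, gamma
* share of target in all that became target or other capture product or solvolysis product, at the outlet or at the end, beta

I start on the fastest rung of the ladder. At the charged concentrations the intermediate lives 0.605 s, far shorter than the 2.4 min half-life of substrate. So substrate → intermediate is the rate-limiting step, the intermediate stays at a quasi-steady state, and each portion divides according to the concentrations of its moment. On the next rung, the second nucleophile decays with a half-life of 6.1 min, longer than the 2.5 min run but not remote from it, so the division drifts slowly.

I carry one quantity, 2.84 at the charge: the capture ratio, the rate of capture of intermediate by second nucleophile over its rate of capture by first nucleophile. Solvolysis adds a smaller term, 0.125, and the target share is one over the sum of one, this term and the ratio, here 25.2% at the charge.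

As a correction I shrink the ratio by decay of second nucleophile and hold c(first nucleophile) at its charge. Gamma, read at mid-run, gives 27.9%. The tanks use their steady-state decay, so delta gives 30.0% and beta gives 37.7%. Zeta I only place between gamma and delta, since its substrate arrives over 2.00 min and reacts later than gamma's; I give it no number.

The forecast names beta, with 30.6% for delta, 29% for zeta, 28.4% for gamma and 36.8% for beta, which are not my figures; its ground reads: “The second nucleophile is the main competitor”.

The simulation gives beta as best at 36.8%, with delta at 30.6%, zeta at 29.2% and gamma at 28.4%. In gamma at 1.02 min the capture ratio reads 2.4, below the 2.84 of the charge. A neighbouring flask is gamma with 0.30 M of second nucleophile, where the ratio at the charge is 1.15. The same mid-run correction then gives 47.1%, and that flask reads 48.1%.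

Its constants were set for the occasion; the flask was simulated.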